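Slowness comes first: why does solid E, turning into J, creep and then halt?

| flask | E | temperature | remark | time |
|---|---|---|---|---|
| Thursday's | 1.4 M | 25 °C | the very flask that is asked about, followed so far |  |
| Friday's | 0.94 M | 10 °C | run made earlier |  |
| flask | 1.4 M | 25 °C |  | 15 h |

| run | time / h | J / % |
|---|---|---|
| Thursday's | 2.00 | 27.7 |
| Thursday's | 4.00 | 48.7 |
| Thursday's | 5.00 | 54.1 |
| Thursday's | 8.00 | 62.5 |
| Thursday's | 10.0 | 61.5 |
| Friday's | 2.00 | 12.0 |
| Friday's | 3.00 | 19.7 |
| Friday's | 6.00 | 38.8 |
| Friday's | 12.0 | 67.7 |
| Friday's | 20.0 | 70.2 |

(scatter of a reading: 1 percentage point)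

- south: change nothing and wait 5.0 h more
- south-east: at 15 h take out 90 % of the J then present, then wait 5.0 h
- north-east: at 15 h raise the temperature by 15 K, then wait 5.0 h

- E is a solid; its amount is given per volume of the solution
- what is taken out of J is counted as made
- at the start none of E is in solution

- J, in percent of the E first charged, at 15 h
- what to do for the largest gain in J; "none" if nothing gains more than 2 percentage points (south / south-east / north-east / none)
- J present, with what was taken out counted in, in percent of the E first charged, after south
- J present, with what was taken out counted in, in percent of the E first charged, after north-east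

*Does Thursday's flask still move at 15 h?* By the readings, no: J stands at 62.5 % at 8.00 h and 61.5 % at 10.0 h. I read a plateau share s = 62.0 %.

*Is that plateau a stop or a balance?* The readings prove neither. But J gains 28 percentage points in the first 2.00 h and just 5.4 points from 4.00 h to 5.00 h, a bend rather than a corner, so I lean to balance.

*Then reckon what?* Reckon the fraction left outside J. Call it the balance ratio ρ, the reacted E standing outside J per part of J at the plateau, an equilibrium constant in plain clothes. Thursday's flask gives ρ = 0.613; Friday's last reading gives 0.425. Friday's run differs from Thursday's in charge as well as in temperature, and its last reading may not be a plateau, so the factor m = 1.44 between the two is a rough reading.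

*And if J is taken out?* Taking 90 % of J leaves the fraction L = 44.2 % in the flask, and the balance turns share s of L back into J. Counted J becomes 83.2 %, a gain of 21 points. Waiting gains nothing. The rise 15 K matches the temperature gap between the runs; laying the whole of m on temperature, a guess these two runs cannot test, I put ρ at 0.885 and J at 53.1 %. My answer is 62.0 % now, and south-east.

The forecast gives 62 % now, 62 % after south, 61.5 % after north-east, and best: none. Its ground: “Waiting, removing J or heating therefore changes little, since nothing remains to convert.”

The flask gives 61.4 % now, 61.4 % after south and 56.0 % after north-east. Best is south-east, gaining 20 points, against 0.037 points for south and −5.3 points for north-east.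

    Z ⇌ J (K = 19.0, k = 6.10 h⁻¹, Ea = 94.0 kJ mol⁻¹, ΔH = 2.00 kJ mol⁻¹)
    Z ⇌ X (K = 2.20, k = 0.512 h⁻¹, Ea = 85.0 kJ mol⁻¹, ΔH = 38.0 kJ mol⁻¹)
    E ⇌ Z, rate k3*(cs3 - [Z]) while solid is left; crystals form when [Z] > cs3 (solubility = 0.110 M, k = 4.23 h⁻¹)
    J ⇌ Q (K = 0.460, k = 0.235 h⁻¹, Ea = 100 kJ mol⁻¹, ΔH = 5.00 kJ mol⁻¹)
    (constants at 25 °C)

While E lasted (70.3 % at 1.50 h, 0 % at 7.50 h), it dissolved to Z, and Z fed J and X, with J made 3.40 times faster than used up, net, at 2.72 h. Between 7.50 h and 15.0 h, J moved from 63.4 % to 61.4 % while Q moved from 25.6 % to 28.2 %. The forecast and I part on removal: ρ from the flask's own J is 0.629, and my gain was 21 points.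

The same flask run at 0 °C still holds 71.1 % of E as solid at 15 h, so it stands at no plateau, and ρ serves there as a rough guide. Carrying Thursday's ρ = 0.613 over with no correction for temperature, J gets 17.9 % from what has left the solid; the computed J is 18.7 %.

(Readings and results stem from a simulated flask on assumed constants, noise included.)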